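## Retrosynthetic overview
- The target comes from O-acetylation of the C6 alcohol (3E,6R,8S)-1,11-di(furan-3-yl)-4,8-dimethylundec-3-en-6-ol.
- Key bond C5–C6: C6 is used as a sparteine-complexed α-carbamoyloxy carbanion (a chiral hydroxyalkyl-anion, d1 equivalent). It captures the nucleophilic CH2 of an (E)-allyl pinacol boronate; a 1,2-metallate shift and B→OH oxidation set (6R) directly.
- East half: (S)-citronellol supplies C8; it is carbamoylated, ozonolysed and reductively coupled with furan-3-ylboronic acid.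
- West half: 3-bromofuran and homoprenyl Grignard give perillene; SeO2 oxidises the (E)-methyl; the allylic alcohol is borylated under Pd catalysis.
- Rings: none is formed. Both furans are bought intact (East furan attached in step 3, West furan in step 4).

Assumption: the SMILES is read as (3E,6R,8S)-1,11-di(furan-3-yl)-4,8-dimethylundec-3-en-6-yl acetate; the locants of this undecene chain are used throughout.

## Route

Step 1
Reactants: 1 (S)-citronellol
Product: 2 (S)-3,7-dimethyloct-6-en-1-yl N,N-diisopropylcarbamate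
Conditions: iPr2NCOCl (1.2 equiv), Et3N (1.5 equiv), CH2Cl2, reflux, 24 h
Reagents that add atoms: N,N-diisopropylcarbamoyl chloride, CC(C)N(C(C)C)C(Cl)=O
Why: Carbamate formation (O-acylation of a primary alcohol); the hindered carbamate is both the protecting group and the later directing and leaving group, and C3 is not touched.

Step 2
Reactants: 2 (S)-3,7-dimethyloct-6-en-1-yl N,N-diisopropylcarbamate
Product: 3 (S)-3-methyl-6-oxohexyl N,N-diisopropylcarbamate
Conditions: O3, CH2Cl2, –78 °C; then PPh3 (1.2 equiv), –78 °C to rt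
Reagents that add atoms: ozone, [O-][O+]=O
Why: Ozonolysis with reductive work-up cleaves the only C=C to the aldehyde; the carbamate is inert and the stereocentre is γ to the CHO, so it cannot epimerise.

Step 3
Reactants: 3 (S)-3-methyl-6-oxohexyl N,N-diisopropylcarbamate; 4 furan-3-ylboronic acid
Product: 6 (S)-6-(furan-3-yl)-3-methylhexyl N,N-diisopropylcarbamate, via aldehyde tosylhydrazone 5 (not isolated)
Conditions: TsNHNH2 (1.05 equiv), 1,4-dioxane, 80 °C, 1 h; then 4 (1.5 equiv), K2CO3 (2 equiv), 110 °C, 4 h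
Reagents that add atoms: p-toluenesulfonyl hydrazide, Cc1ccc(cc1)S(=O)(=O)NN (its atoms are only in intermediate 5; none remain in 6)
Why: Barluenga-type metal-free reductive coupling: Bamford–Stevens formation of the diazoalkane, 1,2-shift of the furyl group from boron to carbon, and protodeboronation of the furylic boronic acid turn CHO into CH2–(3-furyl); no stereocentre is involved.

Step 4
Reactants: 7 5-bromo-2-methylpent-2-ene; 8 3-bromofuran
Product: 10 perillene [3-(4-methylpent-3-en-1-yl)furan], via homoprenylmagnesium bromide 9 (not isolated)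
Conditions: 7 (1.2 equiv), Mg, THF, rt to 40 °C; then 8 (1.0 equiv), NiCl2(dppp) (2 mol %), Et2O, 0 °C to reflux
Reagents that add atoms: magnesium, [Mg] (only in intermediate 9; none remains in 10)
Why: Kumada–Corriu sp3–sp2 coupling; the bidentate phosphine suppresses β-hydride elimination of the primary alkyl, and no metallated furan is generated, so the furan stays 3-substituted.

Step 5
Reactants: 10 perillene
Product: 11 (E)-5-(furan-3-yl)-2-methylpent-2-en-1-ol
Conditions: SeO2 (0.2 equiv), t-BuOOH (2.5 equiv), salicylic acid (0.1 equiv), CH2Cl2, rt, 24 h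
Reagents that add atoms: tert-butyl hydroperoxide, CC(C)(C)OO (terminal oxidant and source of the O atom, delivered through catalytic SeO2, O=[Se]=O)
Why: Sharpless-type catalytic SeO2 allylic oxidation (ene reaction, then [2,3]-sigmatropic shift) attacks the (E)-methyl at the more substituted alkene terminus, which fixes the E-trisubstituted olefin of the target.

Step 6
Reactants: 11 (E)-5-(furan-3-yl)-2-methylpent-2-en-1-ol
Product: 12 2-[(E)-5-(furan-3-yl)-2-methylpent-2-en-1-yl]-4,4,5,5-tetramethyl-1,3,2-dioxaborolane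
Conditions: B2pin2 (1.2 equiv), [Pd(MeCN)4](BF4)2 (5 mol %), DMSO/MeOH 1:1, 40 °C
Reagents that add atoms: bis(pinacolato)diboron, CC1(C)OB(OC1(C)C)B1OC(C)(C)C(C)(C)O1
Why: Pd-catalysed borylation of an allylic alcohol through an η3-allylpalladium intermediate; boron goes to the unhindered CH2 terminus, and the syn-η3 complex keeps the E geometry.

Step 7
Reactants: 6 (S)-6-(furan-3-yl)-3-methylhexyl N,N-diisopropylcarbamate; 12 2-[(E)-5-(furan-3-yl)-2-methylpent-2-en-1-yl]-4,4,5,5-tetramethyl-1,3,2-dioxaborolane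
Product: 16 (3E,6R,8S)-1,11-di(furan-3-yl)-4,8-dimethylundec-3-en-6-ol, via lithiated carbamate 13 (not isolated), via boronate complex 14 (not isolated), via secondary boronic ester 15 (not isolated)
Conditions: 6 (1.4 equiv), (–)-sparteine (1.4 equiv), s-BuLi (1.3 equiv), Et2O, –78 °C, 5 h; 12 (1.0 equiv), –78 °C, 1 h; MgBr2·OEt2 (Lewis-acid promoter, not consumed), reflux, 16 h; then THF, 2 M NaOH, 30% H2O2, 0 °C to rt
Reagents that add atoms: sec-butyllithium, [Li]C(C)CC (Li only in intermediates 13 and 14); hydrogen peroxide, OO (source of the hydroxyl O; the original carbamate O leaves with the carbamate)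
Why: Hoppe sparteine-mediated asymmetric deprotonation followed by lithiation–borylation (Matteson-type 1,2-metallate rearrangement) and oxidation. The carbinol carbon, which would normally be an electrophilic C=O carbon, is used as a configurationally stable α-oxy carbanion and joined to the nucleophilic allyl carbon of 12. (–)-Sparteine/s-BuLi removes the pro-S proton to give the (S)-organolithium; borylation goes with retention, the antiperiplanar allyl shift with inversion and the oxidation with retention, so C6 becomes (R). C8 (from citronellol) and the E-olefin are untouched, and keeping s-BuLi below the amount of 6 limits furan metallation.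

Step 8
Reactants: 16 (3E,6R,8S)-1,11-di(furan-3-yl)-4,8-dimethylundec-3-en-6-ol
Product: 17 (3E,6R,8S)-1,11-di(furan-3-yl)-4,8-dimethylundec-3-en-6-yl acetate
Conditions: Ac2O (2 equiv), pyridine, DMAP (5 mol %), CH2Cl2, 0 °C to rt
Reagents that add atoms: acetic anhydride, CC(=O)OC(C)=O
Why: DMAP-catalysed O-acylation; the C6–O bond is not broken, so the configuration is retained.

## Compound list
1 | (S)-citronellol [(S)-3,7-dimethyloct-6-en-1-ol] | OCC[C@@H](C)CCC=C(C)C | starting material
2 | (S)-3,7-dimethyloct-6-en-1-yl N,N-diisopropylcarbamate | CC(C)N(C(C)C)C(=O)OCC[C@@H](C)CCC=C(C)C | intermediate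
3 | (S)-3-methyl-6-oxohexyl N,N-diisopropylcarbamate | CC(C)N(C(C)C)C(=O)OCC[C@@H](C)CCC=O | intermediate
4 | furan-3-ylboronic acid | OB(O)c1ccoc1 | starting material
5 | N-tosylhydrazone of aldehyde 3 [(S,E)-3-methyl-6-(2-tosylhydrazinylidene)hexyl N,N-diisopropylcarbamate] | CC(C)N(C(C)C)C(=O)OCC[C@@H](C)CC/C=N/NS(=O)(=O)c1ccc(C)cc1 | intermediate
6 | (S)-6-(furan-3-yl)-3-methylhexyl N,N-diisopropylcarbamate | CC(C)N(C(C)C)C(=O)OCC[C@@H](C)CCCc1ccoc1 | intermediate
7 | 5-bromo-2-methylpent-2-ene | CC(C)=CCCBr | starting material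
8 | 3-bromofuran | Brc1ccoc1 | starting material
9 | (4-methylpent-3-en-1-yl)magnesium bromide | CC(C)=CCC[Mg]Br | intermediate
10 | perillene [3-(4-methylpent-3-en-1-yl)furan] | CC(C)=CCCc1ccoc1 | intermediate
11 | (E)-5-(furan-3-yl)-2-methylpent-2-en-1-ol | OC/C(C)=C/CCc1ccoc1 | intermediate
12 | 2-[(E)-5-(furan-3-yl)-2-methylpent-2-en-1-yl]-4,4,5,5-tetramethyl-1,3,2-dioxaborolane | CC1(C)OB(C/C(C)=C/CCc2ccoc2)OC1(C)C | intermediate
13 | [(1S,3S)-1-(diisopropylcarbamoyloxy)-6-(furan-3-yl)-3-methylhexyl]lithium, (–)-sparteine complex | [Li][C@H](OC(=O)N(C(C)C)C(C)C)C[C@@H](C)CCCc1ccoc1 | intermediate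
14 | lithium boronate complex of 13 with 12 (B bears pinacolato, the allyl group and the (S)-α-carbamoyloxyalkyl group) | [Li+].CC1(C)O[B-](C/C(C)=C/CCc2ccoc2)(OC1(C)C)[C@H](OC(=O)N(C(C)C)C(C)C)C[C@@H](C)CCCc2ccoc2 | intermediate
15 | 2-[(3E,6R,8S)-1,11-di(furan-3-yl)-4,8-dimethylundec-3-en-6-yl]-4,4,5,5-tetramethyl-1,3,2-dioxaborolane | CC1(C)OB(OC1(C)C)[C@@H](C/C(C)=C/CCc2ccoc2)C[C@@H](C)CCCc2ccoc2 | intermediate
16 | (3E,6R,8S)-1,11-di(furan-3-yl)-4,8-dimethylundec-3-en-6-ol | O[C@@H](C/C(C)=C/CCc1ccoc1)C[C@@H](C)CCCc1ccoc1 | intermediate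
17 | (3E,6R,8S)-1,11-di(furan-3-yl)-4,8-dimethylundec-3-en-6-yl acetate | CC(=O)O[C@@H](C/C(C)=C/CCc1ccoc1)C[C@@H](C)CCCc1ccoc1 | target

## Step count
Total: 8 steps. Longest linear sequence: 5 steps (1 → 2 → 3 → 7 → 8; the West branch 4 → 5 → 6 → 7 → 8 is equally long).

## Steps most likely to fail

**Step 7 (key coupling).** The risks are competing α-lithiation of the 3-alkylfuran in 6 by s-BuLi, and sluggish or unclean 1,2-shift of the allyl boronate complex. The fallback attaches the East furan only after the C5–C6 bond is made, so no furan meets s-BuLi. It sets out from 3 and comes back at 16.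
- MeOH, cat. PPTS and 3 Å sieves convert 3 into (S)-6,6-dimethoxy-3-methylhexyl N,N-diisopropylcarbamate F1.
- s-BuLi/(–)-sparteine (Et2O, –78 °C) gives the lithiated acetal carbamate F2.
- Addition of 12 gives the lithium boronate complex F3, which rearranges (MgBr2·OEt2, reflux) to the secondary pinacol boronic ester F4.
- NaOH/H2O2 gives (3E,6R,8S)-1-(furan-3-yl)-11,11-dimethoxy-4,8-dimethylundec-3-en-6-ol F5.
- PPTS in wet acetone frees (4S,6R,8E)-11-(furan-3-yl)-6-hydroxy-4,8-dimethylundec-8-enal F6.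
- TsNHNH2, then 4 and K2CO3 in dioxane at 110 °C, pass through the hydroxy aldehyde tosylhydrazone F7 and deliver 16, which goes on to step 8.

**Step 3 (reductive coupling).** The risks are Bamford–Stevens alkene formation from the aliphatic diazoalkane and protodeboronation of 4. The fallback replaces the hydrazone chemistry with an sp3–sp2 Negishi coupling. It sets out from 3 and comes back at 6.
- NaBH4 in MeOH at 0 °C gives (S)-6-hydroxy-3-methylhexyl N,N-diisopropylcarbamate F8.
- I2, PPh3 and imidazole give (S)-6-iodo-3-methylhexyl N,N-diisopropylcarbamate F9.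
- Zinc dust/LiCl in THF at 40 °C gives the alkylzinc iodide [(S)-6-(diisopropylcarbamoyloxy)-4-methylhexyl]zinc iodide F10, used in solution.
- Coupling with 8 under Pd(OAc)2/SPhos gives 6.

**Step 5 (SeO2 oxidation).** The risks are modest conversion, over-oxidation to the enal and oxidative damage to the furan. The fallback builds the E-allylic alcohol by olefination instead of C–H oxidation and replaces steps 4 and 5. It sets out from 8 and comes back at 11.
- n-BuLi in THF at –78 °C gives furan-3-yllithium F11.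
- Oxetane and BF3·OEt2 at –78 °C give 3-(furan-3-yl)propan-1-ol F12.
- Swern oxidation gives 3-(furan-3-yl)propanal F13.
- Wittig reaction with Ph3P=C(CH3)CO2Et in CH2Cl2 gives ethyl (E)-5-(furan-3-yl)-2-methylpent-2-enoate F14.
- DIBAL-H in CH2Cl2 at –78 °C gives 11.

## Further compounds
F1 | step 7 | (S)-6,6-dimethoxy-3-methylhexyl N,N-diisopropylcarbamate | CC(C)N(C(C)C)C(=O)OCC[C@@H](C)CCC(OC)OC
F2 | step 7 | [(1S,3S)-1-(diisopropylcarbamoyloxy)-6,6-dimethoxy-3-methylhexyl]lithium, (–)-sparteine complex | [Li][C@H](OC(=O)N(C(C)C)C(C)C)C[C@@H](C)CCC(OC)OC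
F3 | step 7 | lithium boronate complex of F2 with 12 | [Li+].CC1(C)O[B-](C/C(C)=C/CCc2ccoc2)(OC1(C)C)[C@H](OC(=O)N(C(C)C)C(C)C)C[C@@H](C)CCC(OC)OC
F4 | step 7 | 2-[(3E,6R,8S)-1-(furan-3-yl)-11,11-dimethoxy-4,8-dimethylundec-3-en-6-yl]-4,4,5,5-tetramethyl-1,3,2-dioxaborolane | CC1(C)OB(OC1(C)C)[C@@H](C/C(C)=C/CCc2ccoc2)C[C@@H](C)CCC(OC)OC
F5 | step 7 | (3E,6R,8S)-1-(furan-3-yl)-11,11-dimethoxy-4,8-dimethylundec-3-en-6-ol | O[C@@H](C/C(C)=C/CCc1ccoc1)C[C@@H](C)CCC(OC)OC
F6 | step 7 | (4S,6R,8E)-11-(furan-3-yl)-6-hydroxy-4,8-dimethylundec-8-enal | O[C@@H](C/C(C)=C/CCc1ccoc1)C[C@@H](C)CCC=O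
F7 | step 7 | N-tosylhydrazone of F6 | O[C@@H](C/C(C)=C/CCc1ccoc1)C[C@@H](C)CC/C=N/NS(=O)(=O)c1ccc(C)cc1
F8 | step 3 | (S)-6-hydroxy-3-methylhexyl N,N-diisopropylcarbamate | CC(C)N(C(C)C)C(=O)OCC[C@@H](C)CCCO
F9 | step 3 | (S)-6-iodo-3-methylhexyl N,N-diisopropylcarbamate | CC(C)N(C(C)C)C(=O)OCC[C@@H](C)CCCI
F10 | step 3 | [(S)-6-(diisopropylcarbamoyloxy)-4-methylhexyl]zinc iodide | CC(C)N(C(C)C)C(=O)OCC[C@@H](C)CCC[Zn]I
F11 | step 5 | furan-3-yllithium | [Li]c1ccoc1
F12 | step 5 | 3-(furan-3-yl)propan-1-ol | OCCCc1ccoc1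
F13 | step 5 | 3-(furan-3-yl)propanal | O=CCCc1ccoc1
F14 | step 5 | ethyl (E)-5-(furan-3-yl)-2-methylpent-2-enoate | CCOC(=O)/C(C)=C/CCc1ccoc1
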